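I began with the easy step of counting what goes in; the east run is this very flask, followed as far as 50.0 min.

the same everywhere: substrate 0.20 M (fed, over 10 min)

|  | reagent | initiator | remark | time |
|---|---|---|---|---|
| east | 0.14 M | 2 mM | the very flask that is asked about, followed so far; the fed solution adds 0.10 times the starting volume |  |
| flask | 0.140 M | 2.0 mM | the fed solution adds 0.10 times the starting volume | 4.0 h |

east run (percent of the substrate charged)

| time / min | target / % | substrate / % |
|---|---|---|
| 3.00 | 11 | 14 |
| 10.0 | 73 | 34 |
| 15.0 | 72 | 30 |
| 25.0 | 69 | 30 |
| 40.0 | 68 | 30 |
| 50.0 | 71 | 30 |

(standard deviation of a reading: 1.5 percentage points)

- charges are per starting volume, the dose included; the dosed solution carries all of it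
- the reaction counts as stopped when no species that holds the substrate changes by six tenths of a point or more over the second half of the time
- percentages count the whole charge, also what has not yet gone in

- at 4.0 h, what has stopped the reaction, if anything has (the reagent has run out first / it is still moving / forward and back rates have come level / all of the substrate has reacted)
- how much target there is at 4.0 h, in percent of the substrate charged

I compared two amounts, the reagent charge and the substrate charge, and solved each end. With reagent to spare, the whole substrate charge can become target, a fraction of one. With substrate to spare, and taking one reagent per target, target stops at the reagent charge over the substrate charge. Joined, the two ends give: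

ceiling = smaller of one and (reagent charge / substrate charge) = 70.0%

This ceiling is the largest fraction of the substrate charge that can stand as target at one reagent per target, and in this flask the reagent, charged at less than the substrate, is the limiting reagent. The initiator charge is hardly any of the substrate charge, so I did not count it as a partner. The target readings from 15.0 min to 50.0 min average 70.0%, about the same as the ceiling, and they show no trend. I therefore committed to 70.0% at the asked time.

The forecast said the reagent has run out first, with 70% of target (from 68% to 71.5%), in the words “plateau therefore matches reagent exhaustion”.

In the flask at the asked time, the reagent has run out first: it holds 70.0% of target, with 0% of the reagent left.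

    2 second chain carrier → ended chains B (k = 1.30 × 10⁹ L mol⁻¹ s⁻¹)
    2 first chain carrier → ended chains A (k = 1.30 × 10⁷ L mol⁻¹ s⁻¹)
    initiator → 2 initiating radical (k = 5.90 × 10⁻⁴ s⁻¹)
    substrate + second chain carrier → by-product + first chain carrier (k = 2.80 × 10⁵ L mol⁻¹ s⁻¹)
    reagent + first chain carrier → target + second chain carrier (k = 6.60 × 10⁵ L mol⁻¹ s⁻¹)
    substrate + initiating radical → capped initiator + first chain carrier (k = 2.70 × 10⁶ L mol⁻¹ s⁻¹)

A neighbour charged with 0.056 M of reagent has a ceiling of 28.0% and gives 28.0%, with 0% of its reagent left. This flask has stopped: over the second half of the time, the largest change in the share of the substrate, an intermediate or a product was 0.028 percentage points. Left until 40.0 h, its initiator falls from 0.0204% of its charge to 0%, while substrate stands at 28.6% and target at 70.0%.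

The earlier runs and the new flask are calculated from invented constants; noise was put on by code.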